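## Retrosynthetic overview

- The target is reached by removing three acetates from a triacetate. The triacetate is cut at the bond between C1 of the syringyl ring and C2 of the dioxane ring: a Friedel–Crafts union of free 2,6-dimethoxyphenol with a C2 oxocarbenium ion that already carries the complete (acetylated) stilbene half.
- Enabling feature: C2 is both the acetal-type carbon next to ring oxygen O1 of the 1,4-dioxane ring (so it can be a stabilised cation) and the benzylic carbon para to the phenolic OH of the syringyl ring, whose two ortho positions carry OMe. The acetoxymethyl group on the neighbouring C3 steers the arene trans.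
- The stilbene C=C comes from a Heck coupling of a 7-bromobenzodioxane with 3,5-diacetoxystyrene.
- The dioxane ring is closed at O1–C2 as a lactol when an α-aryloxy ester is reduced. Before that, O4–C3 is made by Mitsunobu inversion of an (S)-glycerate (source of C3) with 5-bromosalicylaldehyde, and O1 is unveiled by Dakin oxidation.
- Ring order: the three benzene rings are bought; the only ring formed is the 1,4-dioxane ring (step 4), before the two C–C couplings (steps 6 and 7).

Key step: step 7

Remark: the dioxane ring is numbered O1, C2 (aryl-bearing), C3 (hydroxymethyl-bearing), O4, which puts the styryl arm at C7 and makes the target the (2R,3R)-trans isomer; methyl (S)-glycerate and 3,5-diacetoxystyrene are taken as purchasable.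

## Route

Step 1
Reactants: 1 methyl (S)-2,3-dihydroxypropanoate
Product: 2 methyl (S)-3-[(tert-butyldimethylsilyl)oxy]-2-hydroxypropanoate
Conditions: TBSCl (1.05 equiv), imidazole, CH2Cl2, −20 °C → 0 °C
Reagents that add atoms: tert-butyldimethylsilyl chloride, CC(C)(C)[Si](C)(C)Cl
Why: Silyl ether formation: the primary hydroxyl of the 1,2-diol should react much faster than the secondary hydroxyl next to the ester, and the stereocentre is not touched.

Step 2
Reactants: 2 methyl (S)-3-[(tert-butyldimethylsilyl)oxy]-2-hydroxypropanoate; 3 5-bromo-2-hydroxybenzaldehyde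
Product: 4 methyl (R)-2-(4-bromo-2-formylphenoxy)-3-[(tert-butyldimethylsilyl)oxy]propanoate
Conditions: PPh3, DIAD, toluene, 0 °C → rt
Reagents that add atoms: none
Why: Mitsunobu etherification: the acidic salicylaldehyde phenol displaces the activated secondary alcohol by SN2 with inversion, so the (S)-carbinol should give the (R)-aryl ether that becomes C3 (routine for lactate-type α-hydroxy esters), with bromine para to the new ether oxygen (future O4).

Step 3
Reactants: 4 methyl (R)-2-(4-bromo-2-formylphenoxy)-3-[(tert-butyldimethylsilyl)oxy]propanoate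
Product: 6 methyl (R)-2-(4-bromo-2-hydroxyphenoxy)-3-hydroxypropanoate, via aryl formate 5 (not isolated)
Conditions: mCPBA, CH2Cl2, 0 °C → rt; aq. Na2S2O3/NaHCO3 wash; then HCl (cat., from AcCl), MeOH, 0 °C → rt
Reagents that add atoms: 3-chloroperoxybenzoic acid (mCPBA), OOC(=O)c1cccc(Cl)c1
Why: Dakin-type Baeyer–Villiger oxidation: the electron-rich ortho-alkoxyaryl group migrates to give formate 5, and acidic methanolysis then frees the phenol (future O1) and the primary alcohol without touching the acid-stable α-aryloxy ester stereocentre.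

Step 4
Reactants: 6 methyl (R)-2-(4-bromo-2-hydroxyphenoxy)-3-hydroxypropanoate
Product: 8 (3R)-7-bromo-3-(hydroxymethyl)-2,3-dihydro-1,4-benzodioxin-2-ol (C2 epimers), via hydroxy aldehyde 7 (not isolated)
Conditions: i-Bu2AlH (4.5 equiv), CH2Cl2/THF, −78 °C; aq. potassium sodium tartrate work-up
Reagents that add atoms: none
Why: Partial reduction of an α-alkoxy ester: the chelated aluminium hemiacetal should survive at −78 °C and give aldehyde 7 on work-up, which the ortho phenol captures by 6-exo-trig hemiacetalisation to close the dioxane ring at O1–C2; C3 is untouched and the new C2 centre is an inconsequential epimer mixture.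

Step 5
Reactants: 8 (3R)-7-bromo-3-(hydroxymethyl)-2,3-dihydro-1,4-benzodioxin-2-ol
Product: 9 [(3R)-2-(acetyloxy)-7-bromo-2,3-dihydro-1,4-benzodioxin-3-yl]methyl acetate (C2 epimers)
Conditions: Ac2O, pyridine, DMAP (cat.), CH2Cl2, 0 °C
Reagents that add atoms: acetic anhydride, CC(=O)OC(C)=O
Why: Esterification (peracetylation as for sugar lactols): the cyclic hemiacetal and the primary alcohol are acylated, giving the anomeric leaving group and the participating ester; the C2 mixture is erased in step 7.

Step 6
Reactants: 9 [(3R)-2-(acetyloxy)-7-bromo-2,3-dihydro-1,4-benzodioxin-3-yl]methyl acetate; 10 5-ethenyl-1,3-phenylene diacetate (3,5-diacetoxystyrene)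
Product: 11 [(3R)-2-(acetyloxy)-7-[(E)-2-(3,5-diacetoxyphenyl)ethenyl]-2,3-dihydro-1,4-benzodioxin-3-yl]methyl acetate (C2 epimers)
Conditions: Pd2(dba)3 (2.5 mol %), P(t-Bu)3·HBF4 (10 mol %), Cy2NMe (1.2 equiv), 1,4-dioxane, 50 °C
Reagents that add atoms: none
Why: Mizoroki–Heck reaction: oxidative addition of the aryl bromide to the electron-rich zerovalent palladium–P(t-Bu)3 catalyst, syn insertion at the terminal carbon of the styrene and syn β-hydride elimination should give the E-stilbene, while the hindered amine base leaves the four esters alone.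

Step 7
Reactants: 11 [(3R)-2-(acetyloxy)-7-[(E)-2-(3,5-diacetoxyphenyl)ethenyl]-2,3-dihydro-1,4-benzodioxin-3-yl]methyl acetate; 12 2,6-dimethoxyphenol (5 equiv)
Product: 15 [(2R,3R)-7-[(E)-2-(3,5-diacetoxyphenyl)ethenyl]-2-(4-hydroxy-3,5-dimethoxyphenyl)-2,3-dihydro-1,4-benzodioxin-3-yl]methyl acetate, via oxocarbenium ion 13 (not isolated), via acetoxonium ion 14 (not isolated)
Conditions: Sc(OTf)3 (20 mol %), 4 Å molecular sieves, CH2Cl2, −20 °C → rt
Reagents that add atoms: none
Why: Sc(OTf)3 should ionise the anomeric acetate of 11 to the O1-stabilised oxocarbenium ion 13, which the carbonyl oxygen of the C3 acetoxymethyl group caps reversibly (6-exo-trig) as the cis-fused acetoxonium ion 14; the para carbon of 12 then attacks C2 from the open face and the arenium ion rearomatises, any O-aryl acetal formed first re-ionising and funnelling to the C-aryl product. The closest known reaction type is the Lewis-acid Friedel–Crafts C-arylation of glycosyl acetates with phenols (aryl C-glycoside synthesis, including the O-to-C rearrangement), with 1,2-trans control by a participating ester. No ring of the target is closed here (the dioxane ring exists since step 4); only the transient 1,3-dioxan-2-ylium ring of 14 forms and opens again. The new stereocentre C2 is set R by the resident C3 centre: attack anti to the acetoxonium bridge (and anti to the C3 substituent in free 13) puts the aryl group trans to CH2OAc, which is also the more stable diequatorial arrangement. The step needs site selectivity for C4 of 12 over C3/C5 and oxygen, and chemoselectivity over the stilbene and the second arene: the two methoxy groups block both ortho positions and shield C3/C5, the para-hydroxyl activates C4, O-alkylation is reversible, the resorcinol ring is deactivated as its diacetate, and excess 12 with catalytic acid at low temperature should keep the E-alkene intact.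

Step 8
Reactants: 15 [(2R,3R)-7-[(E)-2-(3,5-diacetoxyphenyl)ethenyl]-2-(4-hydroxy-3,5-dimethoxyphenyl)-2,3-dihydro-1,4-benzodioxin-3-yl]methyl acetate
Product: 16 target
Conditions: K2CO3 (cat.), MeOH, 0 °C → rt; aq. NH4Cl work-up
Reagents that add atoms: none
Why: Zemplén-type transesterification: catalytic methoxide from K2CO3 in MeOH should remove the two aryl acetates and the primary acetate at or below room temperature, conditions under which the trans-benzodioxane stereocentres and the E-alkene should not change.

## Compound list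

1 | methyl (S)-2,3-dihydroxypropanoate | COC(=O)[C@@H](O)CO | starting material
2 | methyl (S)-3-[(tert-butyldimethylsilyl)oxy]-2-hydroxypropanoate | COC(=O)[C@@H](O)CO[Si](C)(C)C(C)(C)C | intermediate
3 | 5-bromo-2-hydroxybenzaldehyde | O=Cc1cc(Br)ccc1O | starting material
4 | methyl (R)-2-(4-bromo-2-formylphenoxy)-3-[(tert-butyldimethylsilyl)oxy]propanoate | COC(=O)[C@@H](CO[Si](C)(C)C(C)(C)C)Oc1ccc(Br)cc1C=O | intermediate
5 | methyl (R)-2-[4-bromo-2-(formyloxy)phenoxy]-3-[(tert-butyldimethylsilyl)oxy]propanoate | COC(=O)[C@@H](CO[Si](C)(C)C(C)(C)C)Oc1ccc(Br)cc1OC=O | intermediate (not isolated)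
6 | methyl (R)-2-(4-bromo-2-hydroxyphenoxy)-3-hydroxypropanoate | COC(=O)[C@@H](CO)Oc1ccc(Br)cc1O | intermediate
7 | (R)-2-(4-bromo-2-hydroxyphenoxy)-3-hydroxypropanal | O=C[C@@H](CO)Oc1ccc(Br)cc1O | intermediate (not isolated)
8 | (3R)-7-bromo-3-(hydroxymethyl)-2,3-dihydro-1,4-benzodioxin-2-ol (C2 epimers) | OC[C@H]1Oc2ccc(Br)cc2OC1O | intermediate
9 | [(3R)-2-(acetyloxy)-7-bromo-2,3-dihydro-1,4-benzodioxin-3-yl]methyl acetate (C2 epimers) | CC(=O)OC[C@H]1Oc2ccc(Br)cc2OC1OC(C)=O | intermediate
10 | 5-ethenyl-1,3-phenylene diacetate | C=Cc1cc(OC(C)=O)cc(OC(C)=O)c1 | starting material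
11 | [(3R)-2-(acetyloxy)-7-[(E)-2-(3,5-diacetoxyphenyl)ethenyl]-2,3-dihydro-1,4-benzodioxin-3-yl]methyl acetate (C2 epimers) | CC(=O)OC[C@H]1Oc2ccc(/C=C/c3cc(OC(C)=O)cc(OC(C)=O)c3)cc2OC1OC(C)=O | intermediate
12 | 2,6-dimethoxyphenol | COc1cccc(OC)c1O | starting material
13 | (3R)-3-(acetoxymethyl)-7-[(E)-2-(3,5-diacetoxyphenyl)ethenyl]-3H-1,4-benzodioxin-1-ium (C2 oxocarbenium ion) | CC(=O)OC[C@H]1Oc2ccc(/C=C/c3cc(OC(C)=O)cc(OC(C)=O)c3)cc2[O+]=C1 | intermediate (not isolated)
14 | cis-fused 2-methyl-1,3-dioxan-2-ylium (acetoxonium) ion formed from 13 by attack of the C3 acetoxymethyl carbonyl oxygen on C2 | CC1=[O+][C@@H]2Oc3cc(/C=C/c4cc(OC(C)=O)cc(OC(C)=O)c4)ccc3O[C@@H]2CO1 | intermediate (not isolated)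
15 | [(2R,3R)-7-[(E)-2-(3,5-diacetoxyphenyl)ethenyl]-2-(4-hydroxy-3,5-dimethoxyphenyl)-2,3-dihydro-1,4-benzodioxin-3-yl]methyl acetate | COc1cc([C@H]2Oc3cc(/C=C/c4cc(OC(C)=O)cc(OC(C)=O)c4)ccc3O[C@@H]2COC(C)=O)cc(OC)c1O | intermediate
16 | 5-[(E)-2-[(2R,3R)-2-(4-hydroxy-3,5-dimethoxyphenyl)-3-(hydroxymethyl)-2,3-dihydro-1,4-benzodioxin-7-yl]ethenyl]benzene-1,3-diol | COc1cc([C@H]2Oc3cc(/C=C/c4cc(O)cc(O)c4)ccc3O[C@@H]2CO)cc(OC)c1O | target

## Step count and risks

Total step count: 8. Longest linear sequence: 8 steps (1 → 16).

Steps most likely to fail: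

**Step 7.** The weakly nucleophilic para carbon of the phenol may react too slowly. That would leave time for attack through C3/C5 of the phenol, for proton loss from the cation next to C3 (which would erode the C3 configuration), for acid-induced reactions of the stilbene, and for re-ionisation of the new benzylic ether.
Fallback, setting out from 11 and coming back at 15: commercially available 2,6-dimethoxy-4-(4,4,5,5-tetramethyl-1,3,2-dioxaborolan-2-yl)phenol is converted with aqueous KHF2 in MeOH into potassium trifluoro(4-hydroxy-3,5-dimethoxyphenyl)borate F1. F1 is then coupled with 11 under BF3·OEt2 in MeCN/CH2Cl2 at −20 °C, the known BF3-promoted transfer of an aryl group from an organotrifluoroborate to an oxocarbenium ion. The C–C bond then forms at the boron-bearing carbon, which fixes the ring position, and the more reactive nucleophile shortens the exposure to acid; the product is 15.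

**Step 4.** Reduction may run past the aldehyde level, which would also erase the stereocentre because the two hydroxymethyl arms become equal. It may also stall, because the two free hydroxyls consume hydride and form poorly soluble aluminates.
Fallback, setting out from 3 and coming back at 8, which reaches the aldehyde level by oxidative cleavage instead of partial reduction: purchasable (R)-but-3-ene-1,2-diol is monosilylated (TBSCl, imidazole) to (R)-1-[(tert-butyldimethylsilyl)oxy]but-3-en-2-ol F2. Mitsunobu reaction of F2 with 3 (PPh3, DIAD) should give, with inversion, 5-bromo-2-{[(2S)-1-[(tert-butyldimethylsilyl)oxy]but-3-en-2-yl]oxy}benzaldehyde F3. mCPBA then converts F3 into 5-bromo-2-{[(2S)-1-[(tert-butyldimethylsilyl)oxy]but-3-en-2-yl]oxy}phenyl formate F4, whose acidic methanolysis gives (2S)-2-(4-bromo-2-hydroxyphenoxy)but-3-en-1-ol F5. Ozonolysis of F5 (O3, CH2Cl2/MeOH, −78 °C; then Me2S) delivers aldehyde 7, which closes to lactol 8.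

**Step 6.** Oxidative addition into the electron-rich aryl bromide may be slow, so that insertion with the opposite regiochemistry and base- or heat-induced loss of the anomeric acetate compete.
Fallback, setting out from 9 and 10 and coming back at 11: cross-metathesis of 10 with 4,4,5,5-tetramethyl-2-vinyl-1,3,2-dioxaborolane (second-generation Grubbs catalyst, CH2Cl2, 40 °C) should give 5-[(E)-2-(4,4,5,5-tetramethyl-1,3,2-dioxaborolan-2-yl)ethenyl]-1,3-phenylene diacetate F6. Its E geometry is then transferred to 9 by anhydrous Suzuki–Miyaura coupling (Pd(dppf)Cl2, CsF, 1,4-dioxane, 70 °C) to give 11.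

## Further compounds

F1 | step 7 | potassium trifluoro(4-hydroxy-3,5-dimethoxyphenyl)borate | [K+].COc1cc([B-](F)(F)F)cc(OC)c1O
F2 | step 4 | (R)-1-[(tert-butyldimethylsilyl)oxy]but-3-en-2-ol | C=C[C@@H](O)CO[Si](C)(C)C(C)(C)C
F3 | step 4 | 5-bromo-2-{[(2S)-1-[(tert-butyldimethylsilyl)oxy]but-3-en-2-yl]oxy}benzaldehyde | C=C[C@@H](CO[Si](C)(C)C(C)(C)C)Oc1ccc(Br)cc1C=O
F4 | step 4 | 5-bromo-2-{[(2S)-1-[(tert-butyldimethylsilyl)oxy]but-3-en-2-yl]oxy}phenyl formate | C=C[C@@H](CO[Si](C)(C)C(C)(C)C)Oc1ccc(Br)cc1OC=O
F5 | step 4 | (2S)-2-(4-bromo-2-hydroxyphenoxy)but-3-en-1-ol | C=C[C@@H](CO)Oc1ccc(Br)cc1O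
F6 | step 6 | 5-[(E)-2-(4,4,5,5-tetramethyl-1,3,2-dioxaborolan-2-yl)ethenyl]-1,3-phenylene diacetate | CC(=O)Oc1cc(/C=C/B2OC(C)(C)C(C)(C)O2)cc(OC(C)=O)c1
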